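**Plan**

1. Lettering: the ring carbons are a–m in the order of the target SMILES (a carries the decenyl chain, m the ester). The rings are cyclobutane a-b-g-h, cyclohexene b-c-d-e-f-g, cyclopentane f-g-h-i-j and cyclohexene e-f-j-k-l-m.
2. Retrosynthetic cuts, in order: the ester back to CH2OSi on m; the C1'–C2' bond of the side chain (tosylate plus Grignard reagent); C-a–C1' (back to a cyclobutanone); k=l (metathesis); a–b, re-formed as a–d (reverse 1,3-acyl shift); g–f and d–e (Diels–Alder); h–O (dearomatisation); e–m (epoxide opening); i–j (enolate benzylation).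
3. Enabling feature: with a bonded to d instead of b, carbons a, h, g, b, c, d form one six-membered carbocycle with oxygen on a and the chain i–j on the neighbouring h, which is an ortho-alkylphenol. Its o-quinol acetate holds the diene d=c–b=g s-cis, three atoms (h, i, j) from the Z-alkene f=e.
4. Forward ring order: the cyclopentane and ring b-c-d-e-f-g form together in step 14 as an isotwistenone. The cyclobutanone follows by light-driven migration of a from d to b. Ring e-f-j-k-l-m is then closed by metathesis; this must wait for the migration, because in the cage the vinyl group on j points away from m. The chain is joined last.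
5. Stereochemistry: C-j comes from an Evans alkylation, C-m from (R)-2-vinyloxirane opened with inversion, and the Z-alkene from semihydrogenation. C-j (through A(1,3) strain) and the tether fix d, e, f and g and select the reactive h epimer. C-b follows from the suprafacial shift and C-a from equilibration of an aldehyde to the exo face. The E-alkene arrives with the chain fragment.

Key step: step 14

Remark on the chemistry: step 13 cannot control C-h, so 20 denotes the (6S) epimer of a pair that is carried into step 14 unseparated. Compounds 1, 4, 5, 13 and 30 are taken as commercial.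

**Route**

Step 1
Reactants: 1 2-hydroxybenzyl alcohol
Product: 2 [2-(methoxymethoxy)phenyl]methanol
Conditions: MOMCl, K2CO3, acetone, 0 °C to rt
Reagents that add atoms: chloromethyl methyl ether, COCCl
Why: Williamson-type O-alkylation in which carbonate deprotonates only the far more acidic phenol, so the MOM group goes on the ring oxygen and the benzylic alcohol stays free.

Step 2
Reactants: 2 [2-(methoxymethoxy)phenyl]methanol
Product: 3 1-(bromomethyl)-2-(methoxymethoxy)benzene
Conditions: CBr4, PPh3, CH2Cl2, 0 °C
Reagents that add atoms: tetrabromomethane, BrC(Br)(Br)Br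
Why: The Appel reaction converts the primary benzylic alcohol into the bromide under neutral conditions that leave the MOM acetal intact.

Step 3
Reactants: 4 (S)-4-benzyloxazolidin-2-one; 5 (E)-but-2-enoyl chloride
Product: 7 (S)-4-benzyl-3-[(E)-but-2-enoyl]oxazolidin-2-one, via lithium oxazolidinide 6 (not isolated)
Conditions: n-BuLi, THF, −78 °C; then 5, −78 to 0 °C
Reagents that add atoms: none
Why: N-acylation of the lithiated oxazolidinone with an acid chloride is the standard entry to Evans imides.

Step 4
Reactants: 7 (S)-4-benzyl-3-[(E)-but-2-enoyl]oxazolidin-2-one; 3 1-(bromomethyl)-2-(methoxymethoxy)benzene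
Product: 9 (4S)-4-benzyl-3-{(2S)-2-[2-(methoxymethoxy)benzyl]but-3-enoyl}oxazolidin-2-one, via sodium dienolate 8 (not isolated)
Conditions: NaHMDS, THF, −78 °C; then 3, −78 to −40 °C
Reagents that add atoms: none
Why: Deconjugative Evans alkylation, in which γ-deprotonation gives the chelated (Z)-dienolate that reacts at its α-carbon with the benzylic bromide on the face away from the auxiliary benzyl group, forming i–j and setting C-j as S.

Step 5
Reactants: 9 (4S)-4-benzyl-3-{(2S)-2-[2-(methoxymethoxy)benzyl]but-3-enoyl}oxazolidin-2-one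
Product: 10 (2S)-2-[2-(methoxymethoxy)benzyl]but-3-en-1-ol
Conditions: LiBH4, MeOH (1 equiv), Et2O, 0 °C; aqueous work-up
Reagents that add atoms: none
Why: Reductive removal of the auxiliary (imide to primary alcohol) avoids basic hydrolysis, so the α-vinyl stereocentre neither epimerises nor slips into conjugation.

Step 6
Reactants: 10 (2S)-2-[2-(methoxymethoxy)benzyl]but-3-en-1-ol
Product: 11 (2S)-2-[2-(methoxymethoxy)benzyl]but-3-enal
Conditions: Dess–Martin periodinane, NaHCO3, CH2Cl2, 0 °C; used at once
Reagents that add atoms: none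
Why: The buffered Dess–Martin oxidation stops at the aldehyde under near-neutral conditions, which protects the labile α-vinyl stereocentre.

Step 7
Reactants: 11 (2S)-2-[2-(methoxymethoxy)benzyl]but-3-enal
Product: 12 1-[(2S)-4,4-dibromo-2-vinylbut-3-en-1-yl]-2-(methoxymethoxy)benzene
Conditions: CBr4, PPh3, Zn, CH2Cl2, rt (pre-mixed); then 11, 0 °C
Reagents that add atoms: tetrabromomethane, BrC(Br)(Br)Br
Why: The Ramirez dibromoolefination (first half of the Corey–Fuchs sequence) is a non-basic Wittig-type reaction and so leaves C-j untouched.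

Step 8
Reactants: 13 (±)-2-vinyloxirane
Product: 14 (R)-2-vinyloxirane
Conditions: (R,R)-(salen)Co(OAc) (cat.; salen = N,N'-bis(3,5-di-tert-butylsalicylidene)cyclohexane-1,2-diamine dianion), H2O (0.55 equiv), THF, 0 °C to rt; distillation
Reagents that add atoms: none
Why: Hydrolytic kinetic resolution, in which the (R,R) cobalt salen complex hydrolyses the S-epoxide selectively and the volatile R-epoxide is distilled off.

Step 9
Reactants: 12 1-[(2S)-4,4-dibromo-2-vinylbut-3-en-1-yl]-2-(methoxymethoxy)benzene; 14 (R)-2-vinyloxirane
Product: 16 (2R,5S)-5-[2-(methoxymethoxy)benzyl]-2-vinylhept-6-en-3-yn-1-ol, via lithium acetylide 15 (not isolated)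
Conditions: n-BuLi (2.05 equiv), THF, −78 to −20 °C; then BF3·OEt2 and excess 14, −78 °C
Reagents that add atoms: none
Why: The second half of the Corey–Fuchs sequence gives the lithium acetylide, which opens the BF3-activated vinyl epoxide at its allylic carbon by SN2 with inversion (Lewis-acid-promoted alkynylation of epoxides), forming e–m and setting C-m as R.

Step 10
Reactants: 16 (2R,5S)-5-[2-(methoxymethoxy)benzyl]-2-vinylhept-6-en-3-yn-1-ol
Product: 17 tert-butyl{[(2R,5S)-5-[2-(methoxymethoxy)benzyl]-2-vinylhept-6-en-3-yn-1-yl]oxy}diphenylsilane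
Conditions: TBDPSCl, imidazole, CH2Cl2, rt
Reagents that add atoms: tert-butylchlorodiphenylsilane, CC(C)(C)[Si](Cl)(c1ccccc1)c1ccccc1
Why: Silylation of the primary alcohol installs an ether that should withstand the later acid, oxidant, light, ylide and Grignard steps.

Step 11
Reactants: 17 tert-butyl{[(2R,5S)-5-[2-(methoxymethoxy)benzyl]-2-vinylhept-6-en-3-yn-1-yl]oxy}diphenylsilane
Product: 18 1-[(2S,3Z,5R)-5-(tert-butyldiphenylsilyloxymethyl)-2-vinylhepta-3,6-dien-1-yl]-2-(methoxymethoxy)benzene
Conditions: H2 (1 atm), Pd/CaCO3 poisoned with Pb(OAc)2 (Lindlar catalyst), quinoline, EtOAc–hexane, rt; stopped after one equivalent of H2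
Reagents that add atoms: none
Why: Lindlar semihydrogenation delivers H2 syn to the alkyne, which binds the poisoned palladium surface more strongly than the vinyl groups, and so gives the Z-alkene f=e.

Step 12
Reactants: 18 1-[(2S,3Z,5R)-5-(tert-butyldiphenylsilyloxymethyl)-2-vinylhepta-3,6-dien-1-yl]-2-(methoxymethoxy)benzene
Product: 19 2-[(2S,3Z,5R)-5-(tert-butyldiphenylsilyloxymethyl)-2-vinylhepta-3,6-dien-1-yl]phenol
Conditions: conc. HCl (cat.), MeOH, 45 °C
Reagents that add atoms: none
Why: Acid-catalysed acetal exchange with methanol removes the phenolic MOM group, while the acid-stable TBDPS ether and the skipped triene are spectators.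

Step 13
Reactants: 19 2-[(2S,3Z,5R)-5-(tert-butyldiphenylsilyloxymethyl)-2-vinylhepta-3,6-dien-1-yl]phenol
Product: 20 (6S)-6-acetoxy-6-[(2S,3Z,5R)-5-(tert-butyldiphenylsilyloxymethyl)-2-vinylhepta-3,6-dien-1-yl]cyclohexa-2,4-dien-1-one (formed together with its 6R epimer)
Conditions: Pb(OAc)4, CH2Cl2–AcOH, 0 °C, argon; aqueous wash, short silica plug
Reagents that add atoms: lead tetraacetate, CC(=O)O[Pb](OC(C)=O)(OC(C)=O)OC(C)=O
Why: Wessely oxidation, in which the aryloxylead triacetate passes acetate to an ortho carbon and attack at the alkylated, more electron-rich C-h gives the non-enolisable o-quinol acetate; C-h forms without control, so both epimers are carried on.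

Step 14
Reactants: 20 (6S)-6-acetoxy-6-[(2S,3Z,5R)-5-(tert-butyldiphenylsilyloxymethyl)-2-vinylhepta-3,6-dien-1-yl]cyclohexa-2,4-dien-1-one (as the epimer pair)
Product: 21 tricyclic acetoxy ketone (isotwistenone): bicyclo[2.2.2]octenone with bridges a(=O)–h(OAc), b=c and f–e between bridgeheads g and d; cyclopentane f-g-h-i-j; vinyl on j anti to e; C-m, (R)-CH(CH=CH2)CH2OTBDPS, on e syn to the carbonyl bridge; H-e and H-f syn to b=c
Conditions: toluene (high dilution), BHT (cat.), 110 °C, argon
Reagents that add atoms: none
Why: A thermal, concerted, suprafacial [4+2] cycloaddition joins the s-cis-locked diene d=c–b=g of the o-quinol acetate to the tethered Z-alkene f=e, forming g–f and d–e; it belongs to the known intramolecular Diels–Alder reactions of 6-acetoxy-6-alkenylcyclohexa-2,4-dienones that give isotwistenones. The cyclopentane f-g-h-i-j closes in the fused mode of a type 1 reaction (three-atom tether h, i, j between diene terminus g and dienophile carbon f), and ring b-c-d-e-f-g closes as the new six-membered ring of the cycloaddition, which with the bridge a–h makes up the bicyclo[2.2.2]octenone. C-g and C-d follow from the diene face that carries the CH2 tether (anti to the acetoxy group on C-h), and C-f and C-e follow from the tether, which must hold C-j, and through the Z geometry also C-m, over the keto bridge so that H-f and H-e face the new b=c bond. The alkene face is chosen by C-j, because A(1,3) strain against C-m puts H-j in the alkene plane, the tether CH2 on the reacting face and the vinyl group anti, so C-e ends trans to that vinyl group on the cyclopentane. Only the (6S) epimer can adopt this arrangement, whereas its C-h epimer would have to turn the vinyl group into the plane against C-m, so it lags behind or dimerises and is removed by chromatography. Regiochemistry is fixed by the tether length, and the process to beat is bimolecular dimerisation of the dienone, which high dilution and the acetoxy (rather than hydroxy) substituent hold back.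

Step 15
Reactants: 21 tricyclic acetoxy ketone
Product: 22 tricyclic ketone: as 21 but with H on h, pointing toward b=c
Conditions: SmI2 (2.2 equiv), THF–MeOH, −78 °C
Reagents that add atoms: none
Why: SmI2 reduction of an α-acyloxy ketone expels acetate after two single-electron transfers, and the samarium enolate is protonated at C-h on the only face the cyclopentane allows.

Step 16
Reactants: 22 tricyclic ketone
Product: 23 tricyclic divinyl cyclobutanone: cyclobutanone a-b-g-h cis-fused to cyclohexene b-c=d-e-f-g and to cyclopentane f-g-h-i-j; a, h, j and m all on one face of the cyclohexene; vinyl on j and the C-m side chain unchanged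
Conditions: hν (300 nm lamps, Pyrex), degassed benzene (dilute), rt; stopped at partial conversion, 22 recycled
Reagents that add atoms: none
Why: Direct n→π* excitation of the β,γ-unsaturated ketone cleaves the allylic a–d bond and the acyl carbon recombines at b on the same face (photochemical 1,3-acyl shift of bicyclo[2.2.2]octenones to bicyclo[4.2.0]octenones), which sets C-b cis to C-g and moves the alkene to c=d.

Step 17
Reactants: 23 tricyclic divinyl cyclobutanone
Product: 24 tetracyclic cyclobutanone: new cyclohexene e-f-j-k=l-m, trans-fused to the cyclopentane at f–j and cis-fused at e–f; CH2OTBDPS on m trans to C-d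
Conditions: second-generation Grubbs catalyst (H2IMes)(PCy3)Cl2Ru=CHPh (cat.), CH2Cl2 (dilute), 40 °C
Reagents that add atoms: none
Why: Ring-closing metathesis of the two vinyl groups releases ethene and closes the last ring, which is possible only now that the e–f bond is no longer held eclipsed in a bicyclo[2.2.2]octane (in 22 the torsion e–f–j–k is close to anti), while the unstrained c=d alkene stays out and no stereocentre changes.

Step 18
Reactants: 24 tetracyclic cyclobutanone
Product: 25 tetracyclic methyl enol ether (a=CH–OMe, E/Z mixture)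
Conditions: (methoxymethyl)triphenylphosphonium chloride, KOtBu, THF, 0 °C; then 24, 0 °C to rt
Reagents that add atoms: (methoxymethyl)triphenylphosphonium chloride, [Cl-].COC[P+](c1ccccc1)(c1ccccc1)c1ccccc1
Why: The Wittig reaction of the strained, electrophilic cyclobutanone with the methoxymethylidene ylide adds C1' of the side chain as an enol ether whose geometry is of no consequence.

Step 19
Reactants: 25 tetracyclic methyl enol ether
Product: 27 exo aldehyde (CHO on a on the face of H-b and H-h), via endo aldehyde 26 (not isolated)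
Conditions: 1 M HCl, THF, rt; then K2CO3, MeOH, rt
Reagents that add atoms: water, O
Why: Enol ether hydrolysis protonates C-a from the open convex face and so first gives the endo aldehyde, which carbonate-mediated enolisation converts into the thermodynamic exo epimer because the endo position is flanked by C-c and C-i, and this sets C-a.

Step 20
Reactants: 27 exo aldehyde
Product: 28 exo hydroxymethyl compound (a–CH2OH)
Conditions: NaBH4, MeOH, 0 °C
Reagents that add atoms: none
Why: Borohydride reduction of the aldehyde is fast at 0 °C and removes the epimerisable centre's activating group with C-a fixed.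

Step 21
Reactants: 28 exo hydroxymethyl compound
Product: 29 exo tosylate (a–CH2OTs)
Conditions: TsCl, Et3N, DMAP (cat.), CH2Cl2, 0 °C to rt
Reagents that add atoms: 4-toluenesulfonyl chloride, Cc1ccc(cc1)S(=O)(=O)Cl
Why: Sulfonylation of the primary alcohol provides the leaving group for the sp3–sp3 coupling without touching any stereocentre.

Step 22
Reactants: 30 9-bromonon-1-ene
Product: 31 (E)-9-bromonon-2-ene
Conditions: [Cp*Ru(MeCN)3]PF6 (cat.), 2-(diisopropylphosphino)-4-tert-butyl-1-methylimidazole (cat.), acetone, rt
Reagents that add atoms: none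
Why: Catalytic positional alkene isomerisation with the bifunctional Cp*Ru phosphine–imidazole system moves a terminal double bond by one position only and gives the E-2-alkene, the primary bromide being a spectator.

Step 23
Reactants: 31 (E)-9-bromonon-2-ene; 29 exo tosylate
Product: 33 tetracycle bearing the (E)-dec-8-enyl chain on a (exo) and CH2OTBDPS on m, via Grignard reagent 32 (not isolated)
Conditions: Mg, THF, rt; then 29, Li2CuCl4 (cat.), THF, −20 °C to rt
Reagents that add atoms: none
Why: The copper-catalysed coupling of a primary tosylate with an alkyl Grignard reagent (Kochi-type sp3–sp3 coupling) is an SN2 process at the CH2 group, so C-a and the E-alkene are not affected.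

Step 24
Reactants: 33 tetracyclic silyl ether
Product: 34 primary alcohol (m–CH2OH)
Conditions: TBAF, THF, rt
Reagents that add atoms: none
Why: Fluoride-induced desilylation frees the primary alcohol and leaves the three alkenes alone.

Step 25
Reactants: 34 primary alcohol
Product: 36 carboxylic acid (m–CO2H), via aldehyde 35 (not isolated)
Conditions: TEMPO (cat.), PhI(OAc)2 (2.2 equiv), MeCN–H2O, rt
Reagents that add atoms: water, O
Why: Oxoammonium oxidation in aqueous acetonitrile takes the alcohol through the aldehyde hydrate to the acid at near-neutral pH, so the allylic stereocentre C-m does not epimerise and k=l does not move into conjugation.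

Step 26
Reactants: 36 carboxylic acid
Product: 37 CNP0133550.1 (methyl ester, target)
Conditions: TMSCHN2, toluene–MeOH, 0 °C
Reagents that add atoms: (trimethylsilyl)diazomethane, C[Si](C)(C)C=[N+]=[N-]
Why: O-methylation of the acid by diazomethane released in situ needs no base and so keeps C-m and the β,γ-alkene in place.

**Compound list**

1 | 2-hydroxybenzyl alcohol | OCc1ccccc1O | starting material
2 | [2-(methoxymethoxy)phenyl]methanol | COCOc1ccccc1CO | intermediate
3 | 1-(bromomethyl)-2-(methoxymethoxy)benzene | COCOc1ccccc1CBr | intermediate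
4 | (S)-4-benzyloxazolidin-2-one | O=C1N[C@@H](Cc2ccccc2)CO1 | starting material
5 | (E)-but-2-enoyl chloride | C/C=C/C(Cl)=O | starting material
6 | lithium (S)-4-benzyl-2-oxooxazolidin-3-ide | [Li]N1[C@@H](Cc2ccccc2)COC1=O | intermediate
7 | (S)-4-benzyl-3-[(E)-but-2-enoyl]oxazolidin-2-one | C/C=C/C(=O)N1[C@@H](Cc2ccccc2)COC1=O | intermediate
8 | sodium (Z)-dienolate of 7 | [Na+].C=C/C=C(\[O-])N1[C@@H](Cc2ccccc2)COC1=O | intermediate
9 | (4S)-4-benzyl-3-{(2S)-2-[2-(methoxymethoxy)benzyl]but-3-enoyl}oxazolidin-2-one | C=C[C@H](Cc1ccccc1OCOC)C(=O)N2[C@@H](Cc3ccccc3)COC2=O | intermediate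
10 | (2S)-2-[2-(methoxymethoxy)benzyl]but-3-en-1-ol | C=C[C@H](Cc1ccccc1OCOC)CO | intermediate
11 | (2S)-2-[2-(methoxymethoxy)benzyl]but-3-enal | C=C[C@H](Cc1ccccc1OCOC)C=O | intermediate
12 | 1-[(2S)-4,4-dibromo-2-vinylbut-3-en-1-yl]-2-(methoxymethoxy)benzene | C=C[C@H](Cc1ccccc1OCOC)C=C(Br)Br | intermediate
13 | (±)-2-vinyloxirane | C=CC1CO1 | starting material
14 | (R)-2-vinyloxirane | C=C[C@@H]1CO1 | intermediate
15 | lithium acetylide from 12 | C=C[C@H](Cc1ccccc1OCOC)C#C[Li] | intermediate
16 | (2R,5S)-5-[2-(methoxymethoxy)benzyl]-2-vinylhept-6-en-3-yn-1-ol | C=C[C@H](Cc1ccccc1OCOC)C#C[C@H](CO)C=C | intermediate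
17 | TBDPS ether of 16 | C=C[C@H](Cc1ccccc1OCOC)C#C[C@H](CO[Si](c2ccccc2)(c3ccccc3)C(C)(C)C)C=C | intermediate
18 | (2S,3Z,5R)-triene, MOM ether | C=C[C@H](Cc1ccccc1OCOC)/C=C\[C@H](CO[Si](c2ccccc2)(c3ccccc3)C(C)(C)C)C=C | intermediate
19 | (2S,3Z,5R)-triene, free phenol | C=C[C@H](Cc1ccccc1O)/C=C\[C@H](CO[Si](c2ccccc2)(c3ccccc3)C(C)(C)C)C=C | intermediate
20 | (6S)-6-acetoxy-6-alkenylcyclohexa-2,4-dien-1-one | O=C1C=CC=C[C@@]1(OC(C)=O)C[C@@H](C=C)/C=C\[C@H](CO[Si](c2ccccc2)(c3ccccc3)C(C)(C)C)C=C | intermediate
21 | tricyclic acetoxy ketone (isotwistenone) | O=C1[C@@H]2C=C[C@@H]3[C@@]1(OC(C)=O)C[C@@H](C=C)[C@@H]3[C@@H]2[C@H](CO[Si](c4ccccc4)(c5ccccc5)C(C)(C)C)C=C | intermediate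
22 | tricyclic ketone (H on h) | O=C1[C@@H]2C=C[C@@H]3[C@H]1C[C@@H](C=C)[C@@H]3[C@@H]2[C@H](CO[Si](c4ccccc4)(c5ccccc5)C(C)(C)C)C=C | intermediate
23 | tricyclic divinyl cyclobutanone | O=C1[C@H]2C=C[C@@H]([C@H](CO[Si](c4ccccc4)(c5ccccc5)C(C)(C)C)C=C)[C@@H]3[C@H]2[C@H]1C[C@H]3C=C | intermediate
24 | tetracyclic cyclobutanone | O=C1[C@H]2C=C[C@@H]3[C@@H]4[C@H]2[C@H]1C[C@H]4C=C[C@H]3CO[Si](c5ccccc5)(c6ccccc6)C(C)(C)C | intermediate
25 | tetracyclic methyl enol ether | COC=C1[C@H]2C=C[C@@H]3[C@@H]4[C@H]2[C@H]1C[C@H]4C=C[C@H]3CO[Si](c5ccccc5)(c6ccccc6)C(C)(C)C | intermediate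
26 | endo aldehyde | O=C[C@H]1[C@H]2C=C[C@@H]3[C@@H]4[C@H]2[C@H]1C[C@H]4C=C[C@H]3CO[Si](c5ccccc5)(c6ccccc6)C(C)(C)C | intermediate
27 | exo aldehyde | O=C[C@@H]1[C@H]2C=C[C@@H]3[C@@H]4[C@H]2[C@H]1C[C@H]4C=C[C@H]3CO[Si](c5ccccc5)(c6ccccc6)C(C)(C)C | intermediate
28 | exo hydroxymethyl compound | OC[C@@H]1[C@H]2C=C[C@@H]3[C@@H]4[C@H]2[C@H]1C[C@H]4C=C[C@H]3CO[Si](c5ccccc5)(c6ccccc6)C(C)(C)C | intermediate
29 | exo tosylate | Cc7ccc(cc7)S(=O)(=O)OC[C@@H]1[C@H]2C=C[C@@H]3[C@@H]4[C@H]2[C@H]1C[C@H]4C=C[C@H]3CO[Si](c5ccccc5)(c6ccccc6)C(C)(C)C | intermediate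
30 | 9-bromonon-1-ene | C=CCCCCCCCBr | starting material
31 | (E)-9-bromonon-2-ene | C/C=C/CCCCCCBr | intermediate
32 | (E)-non-7-enylmagnesium bromide | C/C=C/CCCCCC[Mg]Br | intermediate
33 | tetracycle with (E)-dec-8-enyl chain, TBDPS ether | C/C=C/CCCCCCC[C@@H]1[C@H]2C=C[C@@H]3[C@@H]4[C@H]2[C@H]1C[C@H]4C=C[C@H]3CO[Si](c5ccccc5)(c6ccccc6)C(C)(C)C | intermediate
34 | primary alcohol | C/C=C/CCCCCCC[C@@H]1[C@H]2C=C[C@@H]3[C@@H]4[C@H]2[C@H]1C[C@H]4C=C[C@H]3CO | intermediate
35 | aldehyde on m | C/C=C/CCCCCCC[C@@H]1[C@H]2C=C[C@@H]3[C@@H]4[C@H]2[C@H]1C[C@H]4C=C[C@H]3C=O | intermediate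
36 | carboxylic acid | C/C=C/CCCCCCC[C@@H]1[C@H]2C=C[C@@H]3[C@@H]4[C@H]2[C@H]1C[C@H]4C=C[C@H]3C(=O)O | intermediate
37 | CNP0133550.1 | C/C=C/CCCCCCC[C@@H]1[C@H]2C=C[C@@H]3[C@@H]4[C@H]2[C@H]1C[C@H]4C=C[C@H]3C(=O)OC | target

**Step count**

Total step count: 26.
Longest linear sequence: 23 steps, from 1 to 37 through steps 1, 2, 4–7, 9–21 and 23–26.

**Steps most likely to fail**

1. Step 14, together with step 13 that feeds it.
   - What may go wrong: acetate may be delivered to the free ortho and para positions of the phenol instead of C-h. In addition, bimolecular dimerisation of the dienone may outrun the slow addition to a Z-alkene flanked by two branched carbons.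
   - Fallback: it sets out from phenol 19 and blocks the para carbon b with a removable halogen. Para-bromination (NBS, MeCN, 0 °C; the phenol ring reacts far faster than the unactivated alkenes) should give the 4-bromophenol F1. Wessely oxidation (Pb(OAc)4, CH2Cl2–AcOH, 0 °C), now without a para outlet, should give the 4-bromo-6-acetoxydienone F2. A halogen on the inner diene carbon is known to slow the [4+2] dimerisation of cyclohexa-2,4-dienones, so F2 can be heated harder (toluene or xylene, 110–140 °C) to give the bromo isotwistenone F3 through the same g–f and d–e bond formation. Radical hydrodebromination of the vinyl bromide (Bu3SnH, AIBN, benzene, 80 °C) returns to the route at 21.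

2. Step 16.
   - What may go wrong: the reaction may stall at a photostationary state. The cyclobutanone may undergo secondary photolysis with loss of CO or of a ketene. Hydrogen transfer from C-h within the acyl/allyl radical pair may open the ring to a ketene. Intersystem crossing may divert material into the oxa-di-π-methane channel.
   - Fallback: the migration is moved ahead of the deacetoxylation, starting from 21. In 21, C-h is quaternary and cannot donate hydrogen to the allyl radical. Irradiation (300 nm, benzene) should give the acetoxy cyclobutanone F4, and SmI2 (THF–MeOH, −78 °C) then removes the α-acetoxy group. C-h is again protonated on the only face the ring fusions allow, and the route is rejoined at 23.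

3. Step 11.
   - What may go wrong: the two terminal vinyl groups may be over-reduced while the hindered internal alkyne, flanked by two tertiary carbons, takes up hydrogen slowly.
   - Fallback: surface hydrogenation is replaced by hydrometalation. Starting from 17, syn-hydrocupration with an N-heterocyclic carbene copper hydride is followed by protonolysis of the alkenylcopper: (IPr)CuCl (cat.), NaOtBu (cat.), polymethylhydrosiloxane, i-BuOH, toluene, rt. Unactivated terminal alkenes do not insert into this hydride, so the Z-alkene should form without touching them. The route is rejoined at 18 and no new compound is made (F0).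

**Further compounds**

F1 | step 14 | 4-bromo-2-[(2S,3Z,5R)-5-(tert-butyldiphenylsilyloxymethyl)-2-vinylhepta-3,6-dien-1-yl]phenol | C=C[C@H](Cc1cc(Br)ccc1O)/C=C\[C@H](CO[Si](c2ccccc2)(c3ccccc3)C(C)(C)C)C=C
F2 | step 14 | 4-bromo analogue of dienone 20 | O=C1C=CC(Br)=C[C@@]1(OC(C)=O)C[C@@H](C=C)/C=C\[C@H](CO[Si](c2ccccc2)(c3ccccc3)C(C)(C)C)C=C
F3 | step 14 | bromo isotwistenone (Br on b of 21) | O=C1[C@@H]2C=C(Br)[C@@H]3[C@@]1(OC(C)=O)C[C@@H](C=C)[C@@H]3[C@@H]2[C@H](CO[Si](c4ccccc4)(c5ccccc5)C(C)(C)C)C=C
F4 | step 16 | acetoxy cyclobutanone (OAc on h of 23) | O=C1[C@H]2C=C[C@@H]([C@H](CO[Si](c4ccccc4)(c5ccccc5)C(C)(C)C)C=C)[C@@H]3[C@H]2[C@@]1(OC(C)=O)C[C@H]3C=C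
F0 | step 11 | none | none
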